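**Retrosynthetic overview**

1. The target is a (2S)-flavanone: ring A (5-OH, 6-prenyl, 7-OMe), ring B (2'-geranyl, 3',4'-OMe) and the pyranone ring C. The route rests on one feature: in the silyl enol ether of the flavanone the C3–C4 bond of ring C is a C=C bond, and C2 is then an allylic carbon bearing O1 and ring B (a branched 1-arylallyl aryl ether).
2. Ring C is cut at C3=C4 by ring-closing metathesis of a diene that joins the TBS enol ether of the ring A acetophenone (C4=CH2) to the (S)-1-arylallyl ether on O1 (C2–CH=CH2). Desilylation then gives the C4 ketone.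
3. C2 is set before ring C exists, by iridium-catalysed branched-selective allylic etherification of the ring A phenol with the ring B cinnamyl carbonate.
4. The ring A phenol comes from 2,6-dihydroxy-4-methoxyacetophenone by mono-MOM protection, O-prenylation and a para-Claisen–Cope shift, which puts the prenyl group at C6 and frees only the O1 hydroxyl. The geranyl chain is held back as the C2' bromide during metathesis and joined afterwards by Stille coupling.
5. Ring order: rings A and B are bought as arenes; ring C is the only ring formed (step 9).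

Key step: step 9

Remark: the (Sa,S,S) phosphoramidite is taken as the antipode that gives the (S)-ether 13. The sense of induction is to be checked on the first run; the (Ra,R,R) ligand does the same chemistry in the mirror-image sense.

**Route**

Step 1
Reactants: 1 2,6-dihydroxy-4-methoxyacetophenone
Product: 2 1-[2-hydroxy-4-methoxy-6-(methoxymethoxy)phenyl]ethan-1-one
Conditions: MOMCl (1.05 equiv), i-Pr2NEt, CH2Cl2, 0 °C → rt
Reagents that add atoms: chloromethyl methyl ether, COCCl
Why: Williamson-type O-alkylation (MOM protection): the diol is symmetric, and after the first etherification the remaining hydroxyl is held in a hydrogen bond to the acetyl group, so the reaction should stop at the mono-MOM ether.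

Step 2
Reactants: 2 1-[2-hydroxy-4-methoxy-6-(methoxymethoxy)phenyl]ethan-1-one; 3 prenyl bromide
Product: 4 1-[4-methoxy-2-(methoxymethoxy)-6-(3-methylbut-2-enyloxy)phenyl]ethan-1-one
Conditions: K2CO3, DMF, 50 °C
Reagents that add atoms: none
Why: Williamson ether synthesis: K2CO3 in DMF is basic enough to open the chelate of the remaining phenol, and the allylic bromide should alkylate the phenoxide on oxygen.

Step 3
Reactants: 4 1-[4-methoxy-2-(methoxymethoxy)-6-(3-methylbut-2-enyloxy)phenyl]ethan-1-one
Product: 7 1-[6-hydroxy-4-methoxy-2-(methoxymethoxy)-3-(3-methylbut-2-enyl)phenyl]ethan-1-one, via ortho-dienone 5 (not isolated), via para-dienone 6 (not isolated)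
Conditions: PhNEt2, 200 °C, sealed tube under Ar
Reagents that add atoms: none
Why: Para-Claisen rearrangement (aromatic Claisen followed by Cope shift): the [3,3] shift to the acetyl-bearing ortho carbon gives a dienone that cannot enolise, so the allyl unit moves on by a second [3,3] shift to the para carbon and tautomerisation restores the arene with a normal prenyl group between OMe and OMOM, leaving free only the hydroxyl that becomes O1; the MOM ether should survive the neutral, amine-buffered thermolysis.

Step 4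
Reactants: 8 2-bromo-3,4-dimethoxybenzaldehyde
Product: 9 ethyl (E)-3-(2-bromo-3,4-dimethoxyphenyl)prop-2-enoate
Conditions: Ph3P=CHCO2Et, toluene, 80 °C
Reagents that add atoms: ethyl (triphenylphosphoranylidene)acetate, CCOC(=O)C=P(c1ccccc1)(c1ccccc1)c1ccccc1
Why: Wittig olefination with a stabilised ylide, which is E-selective with aromatic aldehydes and tolerates the aryl bromide.

Step 5
Reactants: 9 ethyl (E)-3-(2-bromo-3,4-dimethoxyphenyl)prop-2-enoate
Product: 10 (E)-3-(2-bromo-3,4-dimethoxyphenyl)prop-2-en-1-ol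
Conditions: i-Bu2AlH (2.3 equiv), CH2Cl2, −78 → 0 °C; aq. potassium sodium tartrate
Reagents that add atoms: none
Why: 1,2-Reduction of the enoate by i-Bu2AlH at low temperature gives the allylic alcohol without touching the alkene geometry or the C–Br bond.

Step 6
Reactants: 10 (E)-3-(2-bromo-3,4-dimethoxyphenyl)prop-2-en-1-ol
Product: 11 (E)-3-(2-bromo-3,4-dimethoxyphenyl)prop-2-enyl methyl carbonate
Conditions: ClCO2Me, pyridine, CH2Cl2, 0 °C
Reagents that add atoms: methyl chloroformate, COC(=O)Cl
Why: Acylation of the primary allylic alcohol with a chloroformate gives the methyl carbonate, a suitable leaving group for iridium-catalysed allylic substitution because it releases CO2 and methoxide on ionisation.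

Step 7
Reactants: 7 1-[6-hydroxy-4-methoxy-2-(methoxymethoxy)-3-(3-methylbut-2-enyl)phenyl]ethan-1-one; 11 (E)-3-(2-bromo-3,4-dimethoxyphenyl)prop-2-enyl methyl carbonate
Product: 13 1-[6-{[(1S)-1-(2-bromo-3,4-dimethoxyphenyl)prop-2-enyl]oxy}-4-methoxy-2-(methoxymethoxy)-3-(3-methylbut-2-enyl)phenyl]ethan-1-one, via sodium aryloxide 12 (not isolated)
Conditions: NaH (1.0 equiv), THF, 0 °C; then 11 (1.2 equiv), [Ir(cod)Cl]2 (2 mol%), (Sa,S,S)-O,O'-(1,1'-binaphthyl-2,2'-diyl) N,N-bis(1-phenylethyl)phosphoramidite (4 mol%; catalyst pre-activated with n-PrNH2, volatiles removed), THF, rt; stopped at full conversion; Et3N-deactivated silica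
Reagents that add atoms: none
Why: Iridium-catalysed asymmetric allylic etherification of an aryloxide with a linear cinnamyl carbonate: the cyclometallated iridium–phosphoramidite complex ionises the carbonate to an allyliridium species that the aryloxide attacks at the aryl-substituted terminus, so the branched ether should form, and the ligand fixes the face of attack and with it the (S) configuration at the future C2; only one phenol is free, so no regiochemical question arises on ring A.

Step 8
Reactants: 13 1-[6-{[(1S)-1-(2-bromo-3,4-dimethoxyphenyl)prop-2-enyl]oxy}-4-methoxy-2-(methoxymethoxy)-3-(3-methylbut-2-enyl)phenyl]ethan-1-one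
Product: 14 tert-butyl({1-[6-{[(1S)-1-(2-bromo-3,4-dimethoxyphenyl)prop-2-enyl]oxy}-4-methoxy-2-(methoxymethoxy)-3-(3-methylbut-2-enyl)phenyl]ethenyl}oxy)dimethylsilane
Conditions: TBSOTf (1.3 equiv), Et3N (3 equiv), CH2Cl2, −78 → 0 °C; Et3N-deactivated silica
Reagents that add atoms: tert-butyldimethylsilyl trifluoromethanesulfonate, CC(C)(C)[Si](C)(C)OS(=O)(=O)C(F)(F)F
Why: Soft enolisation (silyl triflate and amine): O-silylation of the ketone and deprotonation of its only enolisable position, the methyl group, give the terminal TBS enol ether, while excess Et3N and low temperature should keep the MOM acetal and the ionisable allylic ether intact.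

Step 9
Reactants: 14 tert-butyl({1-[6-{[(1S)-1-(2-bromo-3,4-dimethoxyphenyl)prop-2-enyl]oxy}-4-methoxy-2-(methoxymethoxy)-3-(3-methylbut-2-enyl)phenyl]ethenyl}oxy)dimethylsilane
Product: 15 (2S)-2-(2-bromo-3,4-dimethoxyphenyl)-4-[(tert-butyldimethylsilyl)oxy]-7-methoxy-5-(methoxymethoxy)-6-(3-methylbut-2-enyl)-2H-chromene
Conditions: second-generation Grubbs catalyst RuCl2(=CHPh)(PCy3)(H2IMes) (10 mol%), 1,4-benzoquinone (20 mol%), toluene (0.005 M), 60 °C, Ar sparge, dark
Reagents that add atoms: none
Why: The ruthenium benzylidene exchanges first with the monosubstituted vinyl group of the allylic ether to give the alkylidene at the future C3, which adds across the 1,1-disubstituted silyl enol ether C4=CH2 to a ruthenacyclobutane and cycloreverts, giving the C3=C4 bond and ethylene, which the argon stream removes. The closest known reactions are the ring-closing metathesis of silyl enol ether dienes to cyclic silyl enol ethers and of 2-vinylaryl allyl ethers to 2H-chromenes. Ring C closes as a six-membered ring by intramolecular [2+2] cycloaddition and cycloreversion between two alkenes held ortho to each other on ring A, so at 0.005 M cyclisation should outrun cross metathesis. No stereocentre is formed: C2, set in step 7, is not a reacting carbon, and benzoquinone is added to quench ruthenium hydrides that could move the vinyl double bond into conjugation with O1 and erase C2. The selectivity needed is reaction at the vinyl and enol ether alkenes only: the trisubstituted prenyl alkene is slow in metathesis and could reach either partner only through a meta or para bridge, and the geranyl chain, whose 2,3-alkene would close on the C3 alkylidene to a dihydronaphthalene, is absent, its place at C2' held by bromine. Moderate temperature and exclusion of light guard the 2H-chromene against 6π ring opening, which would racemise C2.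

Step 10
Reactants: 15 (2S)-2-(2-bromo-3,4-dimethoxyphenyl)-4-[(tert-butyldimethylsilyl)oxy]-7-methoxy-5-(methoxymethoxy)-6-(3-methylbut-2-enyl)-2H-chromene
Product: 16 (2S)-2-(2-bromo-3,4-dimethoxyphenyl)-7-methoxy-5-(methoxymethoxy)-6-(3-methylbut-2-enyl)chroman-4-one
Conditions: n-Bu4NF/AcOH (1:1.2), THF, 0 °C
Reagents that add atoms: none
Why: Fluoride-induced desilylation of the silyl enol ether with acetic acid present, so that the enolate is protonated at C3 as it forms and cannot expel O1 (retro-oxa-Michael), which should keep C2 intact.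

Step 11
Reactants: 17 geranyl bromide
Product: 18 tributyl[(2E)-3,7-dimethylocta-2,6-dienyl]stannane
Conditions: n-Bu3SnH, LiN(i-Pr)2, THF, 0 °C; then 17, −78 °C → rt
Reagents that add atoms: tributyltin hydride, CCCC[SnH](CCCC)CCCC
Why: SN2 displacement of the primary allylic bromide by the tributylstannyl anion, which attacks the unhindered α-carbon and leaves the 2E-alkene in place.

Step 12
Reactants: 16 (2S)-2-(2-bromo-3,4-dimethoxyphenyl)-7-methoxy-5-(methoxymethoxy)-6-(3-methylbut-2-enyl)chroman-4-one; 18 tributyl[(2E)-3,7-dimethylocta-2,6-dienyl]stannane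
Product: 19 (2S)-2-{2-[(2E)-3,7-dimethylocta-2,6-dienyl]-3,4-dimethoxyphenyl}-7-methoxy-5-(methoxymethoxy)-6-(3-methylbut-2-enyl)chroman-4-one
Conditions: Pd2(dba)3 (3 mol%), P(t-Bu)3 (12 mol%), CsF (2.2 equiv), 1,4-dioxane, 50 °C
Reagents that add atoms: none
Why: Stille coupling with an allylstannane: the electron-rich, bulky zerovalent palladium–P(t-Bu)3 catalyst inserts into the di-ortho-substituted C–Br bond, fluoride activates the stannane for transmetallation, and reductive elimination at the less hindered allyl terminus should give the linear 2E-geranyl arene.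

Step 13
Reactants: 19 (2S)-2-{2-[(2E)-3,7-dimethylocta-2,6-dienyl]-3,4-dimethoxyphenyl}-7-methoxy-5-(methoxymethoxy)-6-(3-methylbut-2-enyl)chroman-4-one
Product: 20 (2S)-2-{2-[(2E)-3,7-dimethylocta-2,6-dienyl]-3,4-dimethoxyphenyl}-5-hydroxy-7-methoxy-6-(3-methylbut-2-enyl)chroman-4-one (CNP0112088.1)
Conditions: MgBr2·OEt2 (3 equiv), Et2O/CH2Cl2, 0 °C → rt; aq. NH4Cl
Reagents that add atoms: none
Why: Chelation-assisted Lewis acid cleavage of the MOM acetal: MgBr2 binds the C4 carbonyl and the peri C5 oxygen, bromide takes the methoxymethyl group, and the mild conditions should spare the prenyl and geranyl alkenes, the methyl ethers and the C2 stereocentre.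

**Compound list**

1 | 2,6-dihydroxy-4-methoxyacetophenone | CC(=O)c1c(O)cc(OC)cc1O | starting material
2 | 1-[2-hydroxy-4-methoxy-6-(methoxymethoxy)phenyl]ethan-1-one | CC(=O)c1c(O)cc(OC)cc1OCOC | intermediate
3 | prenyl bromide (1-bromo-3-methylbut-2-ene) | CC(C)=CCBr | starting material
4 | 1-[4-methoxy-2-(methoxymethoxy)-6-(3-methylbut-2-enyloxy)phenyl]ethan-1-one | CC(=O)c1c(OCC=C(C)C)cc(OC)cc1OCOC | intermediate
5 | ortho-dienone: 6-acetyl-3-methoxy-5-(methoxymethoxy)-6-(2-methylbut-3-en-2-yl)cyclohexa-2,4-dien-1-one (racemic) | CC(=O)C1(C(C)(C)C=C)C(=O)C=C(OC)C=C1OCOC | intermediate (not isolated)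
6 | para-dienone: 2-acetyl-5-methoxy-3-(methoxymethoxy)-4-(3-methylbut-2-enyl)cyclohexa-2,5-dien-1-one (racemic) | CC(=O)C1=C(OCOC)C(CC=C(C)C)C(OC)=CC1=O | intermediate (not isolated)
7 | 1-[6-hydroxy-4-methoxy-2-(methoxymethoxy)-3-(3-methylbut-2-enyl)phenyl]ethan-1-one | CC(=O)c1c(O)cc(OC)c(CC=C(C)C)c1OCOC | intermediate
8 | 2-bromo-3,4-dimethoxybenzaldehyde | COc1ccc(C=O)c(Br)c1OC | starting material
9 | ethyl (E)-3-(2-bromo-3,4-dimethoxyphenyl)prop-2-enoate | CCOC(=O)/C=C/c1ccc(OC)c(OC)c1Br | intermediate
10 | (E)-3-(2-bromo-3,4-dimethoxyphenyl)prop-2-en-1-ol | OC/C=C/c1ccc(OC)c(OC)c1Br | intermediate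
11 | (E)-3-(2-bromo-3,4-dimethoxyphenyl)prop-2-enyl methyl carbonate | COC(=O)OC/C=C/c1ccc(OC)c(OC)c1Br | intermediate
12 | sodium 2-acetyl-5-methoxy-3-(methoxymethoxy)-4-(3-methylbut-2-enyl)phenoxide | CC(=O)c1c([O-])cc(OC)c(CC=C(C)C)c1OCOC.[Na+] | intermediate (not isolated)
13 | 1-[6-{[(1S)-1-(2-bromo-3,4-dimethoxyphenyl)prop-2-enyl]oxy}-4-methoxy-2-(methoxymethoxy)-3-(3-methylbut-2-enyl)phenyl]ethan-1-one | CC(=O)c1c(O[C@@H](C=C)c2ccc(OC)c(OC)c2Br)cc(OC)c(CC=C(C)C)c1OCOC | intermediate
14 | TBS enol ether of 13 (metathesis precursor) | COc1cc(O[C@@H](C=C)c2ccc(OC)c(OC)c2Br)c(C(=C)O[Si](C)(C)C(C)(C)C)c(OCOC)c1CC=C(C)C | intermediate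
15 | (2S)-2-(2-bromo-3,4-dimethoxyphenyl)-4-[(tert-butyldimethylsilyl)oxy]-7-methoxy-5-(methoxymethoxy)-6-(3-methylbut-2-enyl)-2H-chromene | COc1cc2c(c(OCOC)c1CC=C(C)C)C(O[Si](C)(C)C(C)(C)C)=C[C@@H](c1ccc(OC)c(OC)c1Br)O2 | intermediate
16 | (2S)-2-(2-bromo-3,4-dimethoxyphenyl)-7-methoxy-5-(methoxymethoxy)-6-(3-methylbut-2-enyl)chroman-4-one | COc1cc2c(c(OCOC)c1CC=C(C)C)C(=O)C[C@@H](c1ccc(OC)c(OC)c1Br)O2 | intermediate
17 | geranyl bromide ((2E)-1-bromo-3,7-dimethylocta-2,6-diene) | CC(C)=CCC/C(C)=C/CBr | starting material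
18 | tributyl[(2E)-3,7-dimethylocta-2,6-dienyl]stannane | CCCC[Sn](CCCC)(CCCC)C/C=C(\C)CCC=C(C)C | intermediate
19 | (2S)-2-{2-[(2E)-3,7-dimethylocta-2,6-dienyl]-3,4-dimethoxyphenyl}-7-methoxy-5-(methoxymethoxy)-6-(3-methylbut-2-enyl)chroman-4-one | COc1cc2c(c(OCOC)c1CC=C(C)C)C(=O)C[C@@H](c1ccc(OC)c(OC)c1C/C=C(\C)CCC=C(C)C)O2 | intermediate
20 | (2S)-2-{2-[(2E)-3,7-dimethylocta-2,6-dienyl]-3,4-dimethoxyphenyl}-5-hydroxy-7-methoxy-6-(3-methylbut-2-enyl)chroman-4-one | COc1cc2c(c(O)c1CC=C(C)C)C(=O)C[C@@H](c1ccc(OC)c(OC)c1C/C=C(\C)CCC=C(C)C)O2 | target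

**Count and risks**

Total steps: 13. Longest linear sequence: 9 steps (steps 1, 2, 3, 7, 8, 9, 10, 12, 13 from compound 1; equally steps 4–10, 12, 13 from compound 8).

Steps most likely to fail:

1. Step 9 (ring-closing metathesis). The alkylidene formed at the vinyl group may fail to engage the enol ether, which is electron-rich, 1,1-disubstituted and flanked by two ortho substituents. Catalyst decay, dimerisation by cross metathesis, or hydride-mediated migration of the allylic ether double bond (which would erase C2) could then outrun ring closure. Fallback: set out from 7 and 8. Claisen–Schmidt condensation (KOH, EtOH, rt) should give (E)-3-(2-bromo-3,4-dimethoxyphenyl)-1-[6-hydroxy-4-methoxy-2-(methoxymethoxy)-3-(3-methylbut-2-enyl)phenyl]prop-2-en-1-one F1. Intramolecular oxa-Michael addition (NaOAc, EtOH, reflux) should close it to racemic 2-(2-bromo-3,4-dimethoxyphenyl)-7-methoxy-5-(methoxymethoxy)-6-(3-methylbut-2-enyl)chroman-4-one F2. Kinetic resolution by asymmetric transfer hydrogenation follows (RuCl(p-cymene)(TsDPEN), the antipode that reduces the 2R enantiomer faster, HCO2H/Et3N, rt). It should leave the 2S ketone and turn the 2R ketone into (2R,4R)-2-(2-bromo-3,4-dimethoxyphenyl)-7-methoxy-5-(methoxymethoxy)-6-(3-methylbut-2-enyl)chroman-4-ol F3, which chromatography removes. The route is rejoined at 16.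

2. Step 7 (iridium-catalysed etherification). The ortho-bromo substituent on the cinnamyl unit and the weak nucleophilicity of the chelated 2-acylphenoxide may lower the branched selectivity and the facial selectivity. The catalyst may also re-ionise the product ether, with loss of enantiomeric purity and drift to the linear ether. Fallback: set out from 8. Enantioselective alkynylation (trimethylsilylacetylene, Me2Zn, the ProPhenol antipode that gives the R carbinol, toluene) should give (1R)-1-(2-bromo-3,4-dimethoxyphenyl)-3-(trimethylsilyl)prop-2-yn-1-ol F4. K2CO3 in MeOH should remove the silyl group to give (1R)-1-(2-bromo-3,4-dimethoxyphenyl)prop-2-yn-1-ol F5. Mitsunobu etherification with phenol 7 (PPh3, DIAD, toluene, 0 °C) should proceed with inversion to 1-[6-{[(1S)-1-(2-bromo-3,4-dimethoxyphenyl)prop-2-ynyl]oxy}-4-methoxy-2-(methoxymethoxy)-3-(3-methylbut-2-enyl)phenyl]ethan-1-one F6. Semihydrogenation of the terminal alkyne (H2, Pd/CaCO3 poisoned with Pb(OAc)2, quinoline, EtOAc) rejoins the route at 13.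

3. Step 12 (Stille coupling). Oxidative addition into the hindered, electron-rich C–Br bond may be slow. The allylpalladium intermediate may scramble the allyl terminus (branched coupling) or the 2,3-alkene geometry by σ–π–σ interconversion. Fluoride may enolise the ketone and open ring C by retro-oxa-Michael reaction, eroding C2. Fallback: set out from 15, before desilylation. Bromine–lithium exchange (n-BuLi, THF, −78 °C), transmetallation with CuBr·SMe2 and SN2 allylation of the arylcopper with geranyl bromide 17 should give (2S)-4-[(tert-butyldimethylsilyl)oxy]-2-{2-[(2E)-3,7-dimethylocta-2,6-dienyl]-3,4-dimethoxyphenyl}-7-methoxy-5-(methoxymethoxy)-6-(3-methylbut-2-enyl)-2H-chromene F7. Buffered desilylation (n-Bu4NF/AcOH, THF, 0 °C) rejoins the route at 19, so that steps 10 to 12 are bypassed.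

Further compounds
F1 | step 9 | (E)-3-(2-bromo-3,4-dimethoxyphenyl)-1-[6-hydroxy-4-methoxy-2-(methoxymethoxy)-3-(3-methylbut-2-enyl)phenyl]prop-2-en-1-one | COc1cc(O)c(C(=O)/C=C/c2ccc(OC)c(OC)c2Br)c(OCOC)c1CC=C(C)C
F2 | step 9 | racemic 2-(2-bromo-3,4-dimethoxyphenyl)-7-methoxy-5-(methoxymethoxy)-6-(3-methylbut-2-enyl)chroman-4-one | COc1cc2c(c(OCOC)c1CC=C(C)C)C(=O)CC(c1ccc(OC)c(OC)c1Br)O2
F3 | step 9 | (2R,4R)-2-(2-bromo-3,4-dimethoxyphenyl)-7-methoxy-5-(methoxymethoxy)-6-(3-methylbut-2-enyl)chroman-4-ol | COc1cc2c(c(OCOC)c1CC=C(C)C)[C@H](O)C[C@H](c1ccc(OC)c(OC)c1Br)O2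
F4 | step 7 | (1R)-1-(2-bromo-3,4-dimethoxyphenyl)-3-(trimethylsilyl)prop-2-yn-1-ol | C[Si](C)(C)C#C[C@@H](O)c1ccc(OC)c(OC)c1Br
F5 | step 7 | (1R)-1-(2-bromo-3,4-dimethoxyphenyl)prop-2-yn-1-ol | C#C[C@@H](O)c1ccc(OC)c(OC)c1Br
F6 | step 7 | 1-[6-{[(1S)-1-(2-bromo-3,4-dimethoxyphenyl)prop-2-ynyl]oxy}-4-methoxy-2-(methoxymethoxy)-3-(3-methylbut-2-enyl)phenyl]ethan-1-one | CC(=O)c1c(O[C@@H](C#C)c2ccc(OC)c(OC)c2Br)cc(OC)c(CC=C(C)C)c1OCOC
F7 | step 12 | (2S)-4-[(tert-butyldimethylsilyl)oxy]-2-{2-[(2E)-3,7-dimethylocta-2,6-dienyl]-3,4-dimethoxyphenyl}-7-methoxy-5-(methoxymethoxy)-6-(3-methylbut-2-enyl)-2H-chromene | COc1cc2c(c(OCOC)c1CC=C(C)C)C(O[Si](C)(C)C(C)(C)C)=C[C@@H](c1ccc(OC)c(OC)c1C/C=C(\C)CCC=C(C)C)O2
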